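The ratio c(product)/c(intermediate B) is what I shall follow through this flask.

    intermediate A → intermediate C (k1 = 0.033 /s)
    crystals ⇌ product, rate k2*(cs2 - [product]) while solid is left; crystals form when [product] > cs2 (cs2 = 3.3 mM, k2 = 2.8 /s)
    intermediate C → intermediate B (k3 = 9.6 × 10⁻⁴ /s)
    starting material → intermediate B (k4 = 0.0043 /s)
    starting material ⇌ intermediate A (K5 = 43, k5 = 0.013 /s)
    intermediate B ⇌ product (K6 = 0.39, k6 = 0.070 /s)

starting material 11 mM; time 6.0 min

- east: doubling the solubility in step 2, all else as stated
- west: doubling the dissolution coefficient of step 2, all else as stated

- amounts and yields of product count crystals too
- given per volume of solution although it is solid: crystals
- run time (flask): 6.0 min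

- how much product and crystals together there is at 6.0 min, in percent of the starting material charged
- the change that raises the amount of product and crystals together at 6.0 min, in percent of the starting material charged most ("none" if none brings more than 2 percentage points) (east / west / none)
- amount of product and crystals together at 6.0 min, in percent of the starting material charged, after east

How quickly does that ratio reach its value? The two directions together relax with a half-life of 2.78 s, which is short against the 6.0 min of the flask, so I treat the step as a fast equilibrium and count intermediate B and product as one pool, in which the product share, c(product) over the sum of c(product) and c(intermediate B), is K/(1+K) = 0.281.

How much has reached the pool by then? Starting material goes straight to intermediate B with a fraction 0.249, and the remainder passes through intermediate A into intermediate C, since intermediate A falls back at 3.02 × 10⁻⁴ /s, far slower than it goes on at 0.033 /s. The exit from intermediate C at 9.6 × 10⁻⁴ /s is slower than the steps before it, which makes it the rate-limiting step of that route. Allowing 88.1 s for the passage through the earlier stages, I estimate that intermediate C has released a fraction 0.173 of the charge, so I put the pool at 42.1% and product at 11.8% of the charge.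

But you counted dissolved product alone: what about crystals? With the whole charge of 11 mM in the pool, the share gives 3.09 mM, less than the solubility of 3.3 mM, so I expect this flask to form no crystals, and east and west, which alter step 2, should change nothing; I commit to none as the best change and to 11.8% after east as well.

The forecast gave 11.9%, none and 11.9%, holding that “no crystals ever form and neither change to step 2 has any effect”.

The simulation gives 11.7% against my 11.8%, a gain of 0 percentage points from east and 0 points from west, so none is the best change, and 11.7% stands after east.

In the flask at 6.00 min the relaxation half-life of 2.78 s is short against the 6.0 min run, and the share 0.281 of what is not held as starting material, intermediate A or intermediate C, which stand at 0.212%, 0.169% and 57.5%, comes to 11.8%, with product at 11.7%. In the neighbour flask read at 25 min, intermediate C is down to 19.4% with starting material and intermediate A at 0% and 0%, the same share of the remainder makes 22.6%, and the amount of product and crystals together there is 22.6%.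

All constants were drawn at random within sensible limits; the rest is arithmetic.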